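**Retrosynthetic overview**

1. Helenien (24) is opened at its two ester C–O bonds to lutein (22), which is taken back to its bis-silyl ether 21.
2. 21 is cut at C7=C8 and C7'=C8' (two Julia–Kocienski olefinations) into ring β sulfone 9, crocetindial 19 and ring ε sulfone 18. The plan rests on the C8–C8' segment: an all-E heptaene with methyl groups on C9, C13, C13' and C9' that is crocetindial itself, so ring β (C1–C6, stereocentre C3) and ring ε (C1'–C6', stereocentres C3' and C6') are joined as C10 units through C7 and C7'.
3. 9 comes from ketoisophorone 1: C3 is set by enzymatic C=C reduction followed by equatorial hydride delivery, and C7 is added by carbonylation of enol triflate 5.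
4. 18 comes from (R)-α-ionone 10: C6' is taken from the starting material, C3' is oxygenated by allylic oxidation and set by hydride reduction, and the side chain is cut by ozonolysis while the ring alkene is an enone.
5. No ring is formed anywhere: both six-membered rings come intact from 1 and 10. The order is ring β fragment, ring ε fragment, then the C10 + C20 + C10 union.

Key step: step 16

Assumption: (R)-α-ionone is used in high enantiomeric purity and crocetindial as the all-E isomer; every polyene is handled under argon in dim light.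

**Ring β sulfone (steps 1–8)**

Step 1
Reactants: 1 ketoisophorone (2,6,6-trimethylcyclohex-2-ene-1,4-dione)
Product: 2 (6R)-levodione, (6R)-2,2,6-trimethylcyclohexane-1,4-dione
Conditions: ene-reductase of the old-yellow-enzyme family (OYE2 from Saccharomyces cerevisiae), NADP+ (cat.), glucose dehydrogenase, D-glucose, KH2PO4/K2HPO4 buffer pH 7, 30 °C; prompt extraction
Reagents that add atoms: none
Why: Flavin-dependent ene-reductase reduction of the activated C2=C3 bond (hydride to the β-carbon, proton to the α-carbon from the opposite face) is the established biocatalytic route to this dione, and the fixed binding mode of the substrate in the active site sets the methyl-bearing centre as R.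

Step 2
Reactants: 2 (6R)-levodione
Product: 3 (4R,6R)-actinol, (4R,6R)-4-hydroxy-2,2,6-trimethylcyclohexan-1-one
Conditions: Li[HB(s-Bu)3] (1.05 equiv), THF, −78 °C; H2O; recrystallisation
Reagents that add atoms: none
Why: Chemoselective hydride reduction of the unhindered C4 ketone (the C1 ketone is flanked by the quaternary C2 and the substituted C6), in which the bulky borohydride enters equatorially, anti to the axial C2 methyl group as in the reduction of 3,3,5-trimethylcyclohexanone, so that the new 4R hydroxyl is axial and trans to the C6 methyl group, any cis epimer being removed by recrystallisation.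

Step 3
Reactants: 3 (4R,6R)-actinol
Product: 4 (4R,6R)-4-(tert-butyldimethylsilyloxy)-2,2,6-trimethylcyclohexan-1-one
Conditions: TBSCl, imidazole, DMF, 40 °C
Reagents that add atoms: tert-butyldimethylsilyl chloride, CC(C)(C)[Si](C)(C)Cl
Why: Imidazole-promoted silylation of the secondary alcohol is routine and leaves the hindered ketone untouched.

Step 4
Reactants: 4 silyl ether ketone
Product: 5 (4R)-4-(tert-butyldimethylsilyloxy)-2,6,6-trimethylcyclohex-1-en-1-yl trifluoromethanesulfonate
Conditions: LiN(i-Pr)2 (1.2 equiv), THF, −78 → 0 °C; PhNTf2, 0 → 20 °C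
Reagents that add atoms: N-phenylbis(trifluoromethanesulfonimide), O=S(=O)(N(c1ccccc1)S(=O)(=O)C(F)(F)F)C(F)(F)F
Why: The ketone has a single α-hydrogen (C6), so enolate formation is regiochemically unambiguous and O-sulfonylation of the lithium enolate gives the tetrasubstituted enol triflate, the C6 centre being erased on purpose while the silyloxy-bearing centre (C3 of the carotenoid) stays R.

Step 5
Reactants: 5 enol triflate
Product: 6 methyl (4R)-4-(tert-butyldimethylsilyloxy)-2,6,6-trimethylcyclohex-1-ene-1-carboxylate
Conditions: Pd(OAc)2 (5 mol%), Ph2P(CH2)3PPh2 (10 mol%), CO (1 atm), MeOH, Et3N, DMF, 70 °C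
Reagents that add atoms: carbon monoxide, [C-]#[O+]; methanol, CO
Why: Palladium-catalysed alkoxycarbonylation of an enol triflate (oxidative addition to zerovalent palladium, CO insertion, methanolysis of the acyl complex) installs C7 on the tetrasubstituted ring carbon and tolerates the silyl ether.

Step 6
Reactants: 6 methyl ester
Product: 7 [(4R)-4-(tert-butyldimethylsilyloxy)-2,6,6-trimethylcyclohex-1-en-1-yl]methanol
Conditions: i-Bu2AlH (2.5 equiv), CH2Cl2, −78 → 0 °C; aq. potassium sodium tartrate
Reagents that add atoms: none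
Why: Aluminium hydride 1,2-reduction of the conjugated ester gives the primary allylic alcohol without touching the silyl ether or the ring alkene.

Step 7
Reactants: 7 allylic alcohol
Product: 8 5-({[(4R)-4-(tert-butyldimethylsilyloxy)-2,6,6-trimethylcyclohex-1-en-1-yl]methyl}sulfanyl)-1-phenyl-1H-tetrazole
Conditions: 1-phenyl-1H-tetrazole-5-thiol, PPh3, diisopropyl azodicarboxylate, THF, 0 → 20 °C
Reagents that add atoms: 1-phenyl-1H-tetrazole-5-thiol, Sc1nnnn1-c1ccccc1
Why: Mitsunobu thioetherification, in which the acidic tetrazolethiol displaces the alkoxyphosphonium ion by direct substitution at the primary allylic carbon.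

Step 8
Reactants: 8 sulfide
Product: 9 5-({[(4R)-4-(tert-butyldimethylsilyloxy)-2,6,6-trimethylcyclohex-1-en-1-yl]methyl}sulfonyl)-1-phenyl-1H-tetrazole (ring β sulfone)
Conditions: (NH4)6Mo7O24·4H2O (10 mol%), 30% aq. H2O2, EtOH, 0 → 20 °C
Reagents that add atoms: hydrogen peroxide, OO
Why: Peroxomolybdate-catalysed oxidation of the sulfide through the sulfoxide to the sulfone is the usual entry to tetrazolyl sulfones and should be faster than epoxidation of the hindered tetrasubstituted alkene.

**Ring ε sulfone (steps 9–15; ionone numbering, C6 and C3 become C6' and C3' of the target)**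

Step 9
Reactants: 10 (R)-α-ionone
Product: 11 2-methyl-2-[(E)-2-[(1R)-2,6,6-trimethylcyclohex-2-en-1-yl]ethenyl]-1,3-dioxolane
Conditions: (Me3SiOCH2)2 (1.5 equiv), Me3SiOTf (2 mol%), CH2Cl2, −78 → −20 °C; pyridine quench
Reagents that add atoms: 1,2-bis(trimethylsilyloxy)ethane, C[Si](C)(C)OCCO[Si](C)(C)C
Why: Silyl-triflate-catalysed acetalisation with the bis-silylated glycol converts the C9 carbonyl into its dioxolane under aprotic, low-temperature conditions that neither shift the C7=C8 double bond nor enolise towards C6, so that the side-chain alkene is no longer part of an enone.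

Step 10
Reactants: 11 dioxolane
Product: 12 (4R)-3,5,5-trimethyl-4-[(E)-2-(2-methyl-1,3-dioxolan-2-yl)ethenyl]cyclohex-2-en-1-one
Conditions: Rh2(C6H10NO)4 (dirhodium tetracaprolactamate, 1 mol%), t-BuOOH (70% in H2O, 5 equiv), K2CO3 (0.5 equiv), CH2Cl2, 20 °C
Reagents that add atoms: tert-butyl hydroperoxide, CC(C)(C)OO
Why: Radical allylic C–H oxidation with tert-butyl hydroperoxide (hydrogen abstraction by the tert-butylperoxyl radical, peroxide formation and collapse to the ketone) should occur at the accessible ring methylene C3 next to the trisubstituted alkene in preference to the shielded tertiary C6–H, as is known for α-ionone derivatives.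

Step 11
Reactants: 12 enone dioxolane
Product: 14 (4R)-4-(hydroxymethyl)-3,5,5-trimethylcyclohex-2-en-1-one, via keto aldehyde 13 (not isolated)
Conditions: O3, pyridine (3 equiv), CH2Cl2, −78 °C, Sudan red 7B as end-point indicator; then MeOH, NaBH4 (1.5 equiv), −78 → −40 °C
Reagents that add atoms: ozone, [O-][O+]=O
Why: Ozonolysis by an electrophilic oxidant should cleave the isolated C7=C8 alkene well before the ring C4=C5 bond, which is deactivated as a β,β-disubstituted enone (the selectivity used in side-chain ozonolysis of steroidal 4-en-3-ones), pyridine collapsing the carbonyl oxide to aldehyde 13 at −78 °C and borohydride at that temperature reducing the formyl group but not the hindered conjugated ketone, so that C6 is α to a free aldehyde only briefly.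

Step 12
Reactants: 14 hydroxymethyl enone
Product: 15 (4R)-3,5,5-trimethyl-4-{[(1-phenyl-1H-tetrazol-5-yl)sulfanyl]methyl}cyclohex-2-en-1-one
Conditions: 1-phenyl-1H-tetrazole-5-thiol, PPh3, diisopropyl azodicarboxylate, THF, 0 → 20 °C
Reagents that add atoms: 1-phenyl-1H-tetrazole-5-thiol, Sc1nnnn1-c1ccccc1
Why: Mitsunobu thioetherification of the primary, β-branched alcohol proceeds under essentially neutral conditions that spare the enone and the γ-stereocentre C6.

Step 13
Reactants: 15 keto sulfide
Product: 16 (1R,4R)-3,5,5-trimethyl-4-{[(1-phenyl-1H-tetrazol-5-yl)sulfanyl]methyl}cyclohex-2-en-1-ol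
Conditions: Li[HB(s-Bu)3] (1.2 equiv), THF, −78 °C; H2O; chromatography
Reagents that add atoms: none
Why: 1,2-Reduction of the β,β-disubstituted enone by the bulky borohydride, which in the half-chair with the C6 substituent pseudoaxial (no allylic strain with the C5 methyl group) should approach C3 anti to the axial C1 methyl group and so place the new hydroxyl (3'R in the target) trans to the CH2S group, any cis epimer being removed by chromatography.

Step 14
Reactants: 16 trans hydroxy sulfide
Product: 17 5-({[(1R,4R)-4-(tert-butyldimethylsilyloxy)-2,6,6-trimethylcyclohex-2-en-1-yl]methyl}sulfanyl)-1-phenyl-1H-tetrazole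
Conditions: TBSCl, imidazole, DMF, 20 °C
Reagents that add atoms: tert-butyldimethylsilyl chloride, CC(C)(C)[Si](C)(C)Cl
Why: Standard imidazole-promoted silylation of the secondary allylic alcohol, with no change at either stereocentre.

Step 15
Reactants: 17 silyl ether sulfide
Product: 18 5-({[(1R,4R)-4-(tert-butyldimethylsilyloxy)-2,6,6-trimethylcyclohex-2-en-1-yl]methyl}sulfonyl)-1-phenyl-1H-tetrazole (ring ε sulfone)
Conditions: (NH4)6Mo7O24·4H2O (10 mol%), 30% aq. H2O2, EtOH, 0 → 20 °C
Reagents that add atoms: hydrogen peroxide, OO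
Why: Peroxomolybdate-catalysed sulfide-to-sulfone oxidation, chemoselective over the trisubstituted ring alkene and compatible with the secondary silyl ether.

**Union and completion (steps 16–18)**

Step 16
Reactants: 18 ring ε sulfone; 19 crocetindial; 9 ring β sulfone
Product: 21 lutein bis(tert-butyldimethylsilyl) ether, (3R,3'R,6'R)-3,3'-bis(tert-butyldimethylsilyloxy)-β,ε-carotene, via apo-carotenal 20 (not isolated)
Conditions: 18, KN(SiMe3)2 (1.05 equiv), THF, −78 °C, 15 min, cannulated into 19 (3 equiv) in dilute THF at −60 °C, then 0 °C; THF exchanged for cold hexane and surplus 19 filtered off for re-use; filtrate taken up in THF, −78 °C, pre-formed anion of 9 (1.5 equiv, KN(SiMe3)2, THF, −78 °C) added, then 20 °C; H2O; then I2 (1 mol%), hexane, diffuse daylight, 20 °C; aq. Na2S2O3; chromatography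
Reagents that add atoms: none
Why: Each potassium sulfonyl carbanion adds to a formyl group, the β-alkoxide so formed attacks the tetrazole carbon (Smiles rearrangement, aryl shift from sulfur to oxygen), and the resulting sulfinate expels SO2 and 1-phenyltetrazol-5-olate to give the alkene, which is the Julia–Kocienski olefination as practised on polyenals with phenyltetrazolyl sulfones. No ring is closed and no stereocentre is created: C3, C3' and C6' arrive intact in 9 and 18, and C6'–H, which is not α to the sulfonyl group, should not be touched by the amide base at −78 °C. The step needs mono-olefination of 19 in the first stage and E geometry at C7'=C8' and C7=C8. The first is secured by inverse addition of the more reactive, non-allylic anion of 18 to an excess of 19, whose second formyl group loses its through-conjugated acceptor partner once the first has reacted, and by filtering the sparingly soluble surplus dialdehyde from hexane before the allylic anion of 9 is introduced, so that little free 19 is left to give a symmetrical β,β product. The second is favoured by the open transition state of the potassium species in THF and, for any 7Z or 7'Z isomer (destabilised by the clash between the ring methyl groups and the C9 or C9' substituents), is completed by the closing iodine-catalysed photoequilibration, the chain double bonds of 19 keeping the E geometry they had in the starting dialdehyde.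

Step 17
Reactants: 21 lutein bis(tert-butyldimethylsilyl) ether
Product: 22 lutein, (3R,3'R,6'R)-β,ε-carotene-3,3'-diol
Conditions: Bu4NF (3 equiv), THF, 0 → 20 °C, dark; crystallisation from CH2Cl2/hexane
Reagents that add atoms: none
Why: Fluoride-induced Si–O cleavage under non-acidic conditions, chosen because the allylic C3' hydroxyl of ring ε ionises readily in acid, with crystallisation of the diol expected to remove residual geometric and symmetrical isomers.

Step 18
Reactants: 22 lutein; 23 palmitoyl chloride
Product: 24 helenien, (3R,3'R,6'R)-β,ε-carotene-3,3'-diyl dihexadecanoate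
Conditions: 23 (2.5 equiv), pyridine, 4-(dimethylamino)pyridine (10 mol%), CH2Cl2, 0 → 20 °C, dark; recrystallisation
Reagents that add atoms: none
Why: Acylation of both secondary hydroxyls by the acid chloride under nucleophilic catalysis (acylpyridinium intermediate), the base buffering HCl so that the allylic C3'–O bond is not ionised and C3, C3' and C6' keep their configuration.

**Compound list**

1 | ketoisophorone, 2,6,6-trimethylcyclohex-2-ene-1,4-dione | CC1=CC(=O)CC(C)(C)C1=O | starting material
2 | (6R)-levodione, (6R)-2,2,6-trimethylcyclohexane-1,4-dione | C[C@@H]1CC(=O)CC(C)(C)C1=O | intermediate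
3 | (4R,6R)-actinol, (4R,6R)-4-hydroxy-2,2,6-trimethylcyclohexan-1-one | C[C@@H]1C[C@@H](O)CC(C)(C)C1=O | intermediate
4 | (4R,6R)-4-(tert-butyldimethylsilyloxy)-2,2,6-trimethylcyclohexan-1-one | C[C@@H]1C[C@@H](O[Si](C)(C)C(C)(C)C)CC(C)(C)C1=O | intermediate
5 | (4R)-4-(tert-butyldimethylsilyloxy)-2,6,6-trimethylcyclohex-1-en-1-yl trifluoromethanesulfonate | CC(C)(C)[Si](C)(C)O[C@@H]1CC(C)=C(OS(=O)(=O)C(F)(F)F)C(C)(C)C1 | intermediate
6 | methyl (4R)-4-(tert-butyldimethylsilyloxy)-2,6,6-trimethylcyclohex-1-ene-1-carboxylate | CC(C)(C)[Si](C)(C)O[C@@H]1CC(C)=C(C(=O)OC)C(C)(C)C1 | intermediate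
7 | [(4R)-4-(tert-butyldimethylsilyloxy)-2,6,6-trimethylcyclohex-1-en-1-yl]methanol | CC(C)(C)[Si](C)(C)O[C@@H]1CC(C)=C(CO)C(C)(C)C1 | intermediate
8 | 5-({[(4R)-4-(tert-butyldimethylsilyloxy)-2,6,6-trimethylcyclohex-1-en-1-yl]methyl}sulfanyl)-1-phenyl-1H-tetrazole | CC(C)(C)[Si](C)(C)O[C@@H]1CC(C)=C(CSc2nnnn2-c3ccccc3)C(C)(C)C1 | intermediate
9 | 5-({[(4R)-4-(tert-butyldimethylsilyloxy)-2,6,6-trimethylcyclohex-1-en-1-yl]methyl}sulfonyl)-1-phenyl-1H-tetrazole | CC(C)(C)[Si](C)(C)O[C@@H]1CC(C)=C(CS(=O)(=O)c2nnnn2-c3ccccc3)C(C)(C)C1 | intermediate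
10 | (R)-α-ionone | CC(=O)/C=C/[C@H]1C(C)=CCCC1(C)C | starting material
11 | 2-methyl-2-[(E)-2-[(1R)-2,6,6-trimethylcyclohex-2-en-1-yl]ethenyl]-1,3-dioxolane | CC1(/C=C/[C@H]2C(C)=CCCC2(C)C)OCCO1 | intermediate
12 | (4R)-3,5,5-trimethyl-4-[(E)-2-(2-methyl-1,3-dioxolan-2-yl)ethenyl]cyclohex-2-en-1-one | CC1(/C=C/[C@H]2C(C)=CC(=O)CC2(C)C)OCCO1 | intermediate
13 | (1R)-2,6,6-trimethyl-4-oxocyclohex-2-ene-1-carbaldehyde | O=C[C@H]1C(C)=CC(=O)CC1(C)C | intermediate
14 | (4R)-4-(hydroxymethyl)-3,5,5-trimethylcyclohex-2-en-1-one | OC[C@H]1C(C)=CC(=O)CC1(C)C | intermediate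
15 | (4R)-3,5,5-trimethyl-4-{[(1-phenyl-1H-tetrazol-5-yl)sulfanyl]methyl}cyclohex-2-en-1-one | c1ccccc1-n1nnnc1SC[C@H]1C(C)=CC(=O)CC1(C)C | intermediate
16 | (1R,4R)-3,5,5-trimethyl-4-{[(1-phenyl-1H-tetrazol-5-yl)sulfanyl]methyl}cyclohex-2-en-1-ol | c1ccccc1-n1nnnc1SC[C@H]1C(C)=C[C@H](O)CC1(C)C | intermediate
17 | 5-({[(1R,4R)-4-(tert-butyldimethylsilyloxy)-2,6,6-trimethylcyclohex-2-en-1-yl]methyl}sulfanyl)-1-phenyl-1H-tetrazole | c1ccccc1-n1nnnc1SC[C@H]1C(C)=C[C@H](O[Si](C)(C)C(C)(C)C)CC1(C)C | intermediate
18 | 5-({[(1R,4R)-4-(tert-butyldimethylsilyloxy)-2,6,6-trimethylcyclohex-2-en-1-yl]methyl}sulfonyl)-1-phenyl-1H-tetrazole | O=S(=O)(C[C@H]1C(C)=C[C@H](O[Si](C)(C)C(C)(C)C)CC1(C)C)c2nnnn2-c3ccccc3 | intermediate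
19 | crocetindial, (all-E)-2,6,11,15-tetramethylhexadeca-2,4,6,8,10,12,14-heptaenedial | O=C/C(C)=C/C=C/C(C)=C/C=C/C=C(C)/C=C/C=C(C)/C=O | starting material
20 | (3R,6R)-3-(tert-butyldimethylsilyloxy)-8'-apo-ε-caroten-8'-al | O=C/C(C)=C/C=C/C(C)=C/C=C/C=C(C)/C=C/C=C(C)/C=C/[C@H]1C(C)=C[C@H](O[Si](C)(C)C(C)(C)C)CC1(C)C | intermediate
21 | lutein bis(tert-butyldimethylsilyl) ether | CC(C)(C)[Si](C)(C)O[C@@H]1CC(C)=C(/C=C/C(C)=C/C=C/C(C)=C/C=C/C=C(C)/C=C/C=C(C)/C=C/[C@H]2C(C)=C[C@H](O[Si](C)(C)C(C)(C)C)CC2(C)C)C(C)(C)C1 | intermediate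
22 | lutein, (3R,3'R,6'R)-β,ε-carotene-3,3'-diol | O[C@@H]1CC(C)=C(/C=C/C(C)=C/C=C/C(C)=C/C=C/C=C(C)/C=C/C=C(C)/C=C/[C@H]2C(C)=C[C@H](O)CC2(C)C)C(C)(C)C1 | intermediate
23 | palmitoyl chloride | CCCCCCCCCCCCCCCC(Cl)=O | starting material
24 | helenien, (3R,3'R,6'R)-β,ε-carotene-3,3'-diyl dihexadecanoate | CCCCCCCCCCCCCCCC(=O)O[C@@H]1CC(C)=C(/C=C/C(C)=C/C=C/C(C)=C/C=C/C=C(C)/C=C/C=C(C)/C=C/[C@H]2C(C)=C[C@H](OC(=O)CCCCCCCCCCCCCCC)CC2(C)C)C(C)(C)C1 | target

**Step count and risks**

Total step count: 18. Longest linear sequence: 11 steps (steps 1–8, then 16, 17 and 18).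

Steps most likely to fail:

Step 16. The first olefination may run on to bis-olefination, or dissolved dialdehyde may pass the filtration and be converted by the anion of 9 into a symmetrical C40 by-product that is hard to separate from 21; incomplete E control at the new double bonds is a lesser concern because it is corrected by equilibration. Fallback, setting out from 19 and returning at 21: one formyl group is masked before any olefination. Treatment of 19 with one equivalent of 2,2-dimethylpropane-1,3-diol (pyridinium p-toluenesulfonate, benzene, removal of water) gives crocetindial mono(2,2-dimethylpropane-1,3-diyl) acetal F1, which is separated by chromatography from 19 and the bis-acetal, both being recycled. F1 is olefinated with the potassium anion of 18 to give the C30 acetal F2. Mild hydrolysis (pyridinium p-toluenesulfonate, wet acetone) then liberates 20, which is now isolated and purified, and 20 with the potassium anion of 9 gives 21.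

Step 11. Ozone may go on to attack the ring enone once the side-chain alkene is consumed, and configuration at C6 may be lost by enolisation while the formyl group of 13 is free. Fallback, setting out from 12 and returning at 14: the cleavage is split into dihydroxylation and glycol fission. OsO4 (cat.) with N-methylmorpholine N-oxide in acetone/H2O, which discriminates sharply between an isolated alkene and an enone, gives (4R)-4-[1,2-dihydroxy-2-(2-methyl-1,3-dioxolan-2-yl)ethyl]-3,5,5-trimethylcyclohex-2-en-1-one F3, a stable diol that can be purified. NaIO4 on silica gel in CH2Cl2 at 0 °C cleaves F3 to 13 under neutral conditions, and the filtrate is run directly into NaBH4/MeOH at −78 °C to give 14.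

Step 13. Facial selectivity of hydride delivery to the ring ketone may be poor, giving much of the cis alcohol. Fallback, setting out from 15 and returning at 16: the stereocentre is corrected by inversion. Reduction of 15 (NaBH4, CeCl3·7H2O, MeOH, −40 °C, Luche reduction) is accepted as a mixture, 16 is separated, and the cis epimer (1S,4R)-3,5,5-trimethyl-4-{[(1-phenyl-1H-tetrazol-5-yl)sulfanyl]methyl}cyclohex-2-en-1-ol F4 is subjected to Mitsunobu esterification with 4-nitrobenzoic acid (PPh3, diisopropyl azodicarboxylate, THF) to give, with inversion at the carbinol carbon, (1R,4R)-3,5,5-trimethyl-4-{[(1-phenyl-1H-tetrazol-5-yl)sulfanyl]methyl}cyclohex-2-en-1-yl 4-nitrobenzoate F5. Methanolysis of F5 (K2CO3, MeOH, 0 °C) gives 16.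

Further compounds
F1 | step 16 | crocetindial mono(2,2-dimethylpropane-1,3-diyl) acetal, (all-E)-15-(5,5-dimethyl-1,3-dioxan-2-yl)-2,6,11-trimethylhexadeca-2,4,6,8,10,12,14-heptaenal | O=C/C(C)=C/C=C/C(C)=C/C=C/C=C(C)/C=C/C=C(C)/C1OCC(C)(C)CO1
F2 | step 16 | (3R,6R)-3-(tert-butyldimethylsilyloxy)-8'-apo-ε-caroten-8'-al 2,2-dimethylpropane-1,3-diyl acetal | CC1(C)COC(OC1)/C(C)=C/C=C/C(C)=C/C=C/C=C(C)/C=C/C=C(C)/C=C/[C@H]1C(C)=C[C@H](O[Si](C)(C)C(C)(C)C)CC1(C)C
F3 | step 11 | (4R)-4-[1,2-dihydroxy-2-(2-methyl-1,3-dioxolan-2-yl)ethyl]-3,5,5-trimethylcyclohex-2-en-1-one (syn diol, both side-chain diastereomers) | CC1(OCCO1)C(O)C(O)[C@H]1C(C)=CC(=O)CC1(C)C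
F4 | step 13 | (1S,4R)-3,5,5-trimethyl-4-{[(1-phenyl-1H-tetrazol-5-yl)sulfanyl]methyl}cyclohex-2-en-1-ol | c1ccccc1-n1nnnc1SC[C@H]1C(C)=C[C@@H](O)CC1(C)C
F5 | step 13 | (1R,4R)-3,5,5-trimethyl-4-{[(1-phenyl-1H-tetrazol-5-yl)sulfanyl]methyl}cyclohex-2-en-1-yl 4-nitrobenzoate | c1ccccc1-n1nnnc1SC[C@H]1C(C)=C[C@H](OC(=O)c2ccc(cc2)[N+](=O)[O-])CC1(C)C
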